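**Plan**

- Retrosynthesis: the 7-O–aroyl bond is cut last. Before it, C3=C2 and C4–C3 of ring C are cut, which removes C3 as a one-carbon ylide and leaves a benzoic acid (C4 on C4a of ring A) whose ortho oxygen (O1) carries ring B as a 4-methoxybenzoate (C2).
- Enabling feature: C3 is the only hydrogen-bearing carbon of ring C and lies between C4 and C2, both at the carboxyl oxidation level, with C2 already bonded to O1 and to ring B.
- Ring A is bought as 1,2,4,5-tetramethoxybenzene. Two lithiations at the C–H bonds flanked by methoxy groups add the 7-oxygen and the carboxyl carbon, and one chelation-controlled demethylation ortho to the carboxyl group breaks the symmetry and frees O1.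
- Forward order: ring A is functionalised (steps 1–4), ring B is attached as the ester of both phenols (step 5), ring C is closed last by ylide acylation and intramolecular ester Wittig olefination (step 7), and the 7-O-ester is removed by methanolysis (step 8).
- Stereochemistry: the target has no stereocentre and no stereogenic double bond, so nothing has to be set.

Key step: step 7

Assumption: the four starting materials are purchasable, and because the carboxyl group that becomes C4 is flanked by two ortho oxygen substituents it is activated as its acid chloride, the most electrophilic acyl donor for a silylated ylide.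

**Route**

Step 1
Reactants: 1 1,2,4,5-tetramethoxybenzene
Product: 4 2,3,5,6-tetramethoxyphenol, via aryllithium 2 (not isolated), via dimethyl arylboronate 3 (not isolated)
Conditions: n-BuLi, THF, 0 °C to rt; B(OMe)3, −78 °C to rt; H2O2, AcOH, 0 °C
Reagents that add atoms: hydrogen peroxide, OO
Why: Directed ortho-lithiation should take place at one of the two symmetry-equivalent C–H bonds flanked by two methoxy groups, and borylation followed by peroxide oxidation (1,2-aryl shift from boron to oxygen) should convert the aryllithium into the phenol whose oxygen becomes the 7-OH of the target.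

Step 2
Reactants: 4 2,3,5,6-tetramethoxyphenol
Product: 5 1,2,4,5-tetramethoxy-3-(propan-2-yloxy)benzene
Conditions: 2-bromopropane, K2CO3, DMF, 60 °C
Reagents that add atoms: 2-bromopropane, CC(C)Br
Why: Williamson ether synthesis on the phenoxide should give an isopropyl ether that withstands butyllithium and aqueous acid and can later be cleaved by BCl3 in the presence of aryl methyl ethers.

Step 3
Reactants: 5 1,2,4,5-tetramethoxy-3-(propan-2-yloxy)benzene
Product: 7 2,3,5,6-tetramethoxy-4-(propan-2-yloxy)benzoic acid, via aryllithium 6 (not isolated)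
Conditions: n-BuLi, TMEDA, THF, 0 °C; CO2, −78 °C to rt; aq. HCl
Reagents that add atoms: carbon dioxide, O=C=O
Why: Directed ortho-lithiation at the only ring C–H left, again flanked by two methoxy groups, followed by carboxylation should install the carbon that becomes C4 and give a symmetric acid in which the two ortho methoxy groups are equivalent.

Step 4
Reactants: 7 2,3,5,6-tetramethoxy-4-(propan-2-yloxy)benzoic acid
Product: 8 2,4-dihydroxy-3,5,6-trimethoxybenzoic acid
Conditions: BCl3 (4 equiv), CH2Cl2, −78 to 0 °C; ice water; used at once
Reagents that add atoms: none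
Why: Lewis-acid ether cleavage with BCl3 should remove the isopropyl group and, by chelation-controlled demethylation through a six-membered boron chelate with the carboxyl group, one of the two equivalent ortho methoxy groups, after which the salicylate boron chelate should shield the second ortho methoxy group so that the symmetry is broken only once.

Step 5
Reactants: 8 2,4-dihydroxy-3,5,6-trimethoxybenzoic acid; 9 4-methoxybenzoyl chloride
Product: 10 2,4-bis[(4-methoxybenzoyl)oxy]-3,5,6-trimethoxybenzoic acid
Conditions: 9 (3 equiv), pyridine, DMAP (cat.), CH2Cl2, 0 °C to rt; H2O–pyridine, rt; aq. HCl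
Reagents that add atoms: none
Why: DMAP-catalysed O-acylation (esterification with an acid chloride) of both phenols should bring in ring B on the 2-oxygen and protect the 4-oxygen with the same group, and the aqueous pyridine stage should hydrolyse any mixed anhydride formed at the hindered carboxyl group back to the acid.

Step 6
Reactants: 11 methyltriphenylphosphonium bromide; 12 chlorotrimethylsilane
Product: 15 (trimethylsilylmethylene)triphenylphosphorane, via methylenetriphenylphosphorane 13 (not isolated), via silylmethylphosphonium chloride 14 (not isolated)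
Conditions: 11 (2 equiv), n-BuLi (2 equiv), THF, 0 °C to rt; 12 (1 equiv), 0 °C to rt; filtered under argon, used as THF solution
Reagents that add atoms: none
Why: Deprotonation of the phosphonium salt should give the methylene ylide, which is C-silylated by Me3SiCl and then deprotonated by the second equivalent of methylene ylide (transylidation) to give the silyl-stabilised ylide.

Step 7
Reactants: 10 2,4-bis[(4-methoxybenzoyl)oxy]-3,5,6-trimethoxybenzoic acid; 15 (trimethylsilylmethylene)triphenylphosphorane
Product: 18 5,6,8-trimethoxy-2-(4-methoxyphenyl)-4-oxo-4H-chromen-7-yl 4-methoxybenzoate, via aroyl chloride 16 (not isolated), via aroylmethylenephosphorane 17 (not isolated)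
Conditions: (COCl)2, DMF (cat.), CH2Cl2, 0 °C to rt, evaporation; THF, −78 °C, 15 (1.05 equiv) added dropwise, to rt; volatiles removed; toluene, reflux
Reagents that add atoms: none
Why: Oxalyl chloride should turn the acid into acid chloride 16, which acylates the ylide carbon of 15 at low temperature and loses Me3SiCl by chloride attack on silicon, so that acylphosphorane 17 forms without a second equivalent of ylide and the C4–C3 bond is made (acylation of a C-silylated phosphorus ylide by an acid chloride). On heating, the stabilised ylide carbon should add to the carbonyl of the neighbouring 4-methoxybenzoate and the oxaphosphetane should collapse with loss of Ph3PO to give C3=C2 with O1 already on C2; the closest known reaction is the intramolecular Wittig olefination of (2-acyloxybenzoyl)methylenephosphoranes to chromones and flavones. Ring C closes by a 6-exo-trig addition to the ester carbonyl followed by cycloreversion, and no stereocentre is formed. The step needs acylation of the ylide at the carboxyl carbon and not at either aryl ester: the acid chloride is by far the most electrophilic carbonyl present, its two ortho oxygen substituents favour an acylium-like, little-hindered transition state, and 15 is added to 16 so that no free silyl ylide is left to attack the esters. Only the ester on the oxygen ortho to the acyl group can reach the ylide carbon, so the ester para to it stays a spectator and serves as the protecting group of the 7-oxygen.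

Step 8
Reactants: 18 5,6,8-trimethoxy-2-(4-methoxyphenyl)-4-oxo-4H-chromen-7-yl 4-methoxybenzoate
Product: 19 7-hydroxy-5,6,8-trimethoxy-2-(4-methoxyphenyl)-4H-chromen-4-one (7-hydroxy-4',5,6,8-tetramethoxyflavone)
Conditions: K2CO3 (1.5 equiv), MeOH–THF, rt; aq. HCl
Reagents that add atoms: none
Why: Base-mediated transesterification (methanolysis) should cleave the aryl 4-methoxybenzoate, whose leaving group is a vinylogous carboxylate conjugated with the C4 carbonyl, while the pyranone ring and the methyl ethers are inert to K2CO3 in methanol at room temperature.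

**Compound list**

1 | 1,2,4,5-tetramethoxybenzene | COc1cc(OC)c(OC)cc1OC | starting material
2 | (2,3,5,6-tetramethoxyphenyl)lithium | [Li]c1c(OC)c(OC)cc(OC)c1OC | intermediate
3 | dimethyl (2,3,5,6-tetramethoxyphenyl)boronate | COB(OC)c1c(OC)c(OC)cc(OC)c1OC | intermediate
4 | 2,3,5,6-tetramethoxyphenol | COc1cc(OC)c(OC)c(O)c1OC | intermediate
5 | 1,2,4,5-tetramethoxy-3-(propan-2-yloxy)benzene | COc1cc(OC)c(OC)c(OC(C)C)c1OC | intermediate
6 | [2,3,5,6-tetramethoxy-4-(propan-2-yloxy)phenyl]lithium | [Li]c1c(OC)c(OC)c(OC(C)C)c(OC)c1OC | intermediate
7 | 2,3,5,6-tetramethoxy-4-(propan-2-yloxy)benzoic acid | COc1c(OC)c(C(=O)O)c(OC)c(OC)c1OC(C)C | intermediate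
8 | 2,4-dihydroxy-3,5,6-trimethoxybenzoic acid | COc1c(O)c(OC)c(O)c(C(=O)O)c1OC | intermediate
9 | 4-methoxybenzoyl chloride | COc1ccc(C(Cl)=O)cc1 | starting material
10 | 2,4-bis[(4-methoxybenzoyl)oxy]-3,5,6-trimethoxybenzoic acid | COc1ccc(C(=O)Oc2c(OC)c(OC)c(C(=O)O)c(OC(=O)c3ccc(OC)cc3)c2OC)cc1 | intermediate
11 | methyltriphenylphosphonium bromide | C[P+](c1ccccc1)(c1ccccc1)c1ccccc1.[Br-] | starting material
12 | chlorotrimethylsilane | C[Si](C)(C)Cl | starting material
13 | methylenetriphenylphosphorane | C=P(c1ccccc1)(c1ccccc1)c1ccccc1 | intermediate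
14 | (trimethylsilylmethyl)triphenylphosphonium chloride | C[Si](C)(C)C[P+](c1ccccc1)(c1ccccc1)c1ccccc1.[Cl-] | intermediate
15 | (trimethylsilylmethylene)triphenylphosphorane | C[Si](C)(C)C=P(c1ccccc1)(c1ccccc1)c1ccccc1 | intermediate
16 | 2,4-bis[(4-methoxybenzoyl)oxy]-3,5,6-trimethoxybenzoyl chloride | COc1ccc(C(=O)Oc2c(OC)c(OC)c(C(Cl)=O)c(OC(=O)c3ccc(OC)cc3)c2OC)cc1 | intermediate
17 | {2,4-bis[(4-methoxybenzoyl)oxy]-3,5,6-trimethoxybenzoyl}methylenetriphenylphosphorane | COc1ccc(C(=O)Oc2c(OC)c(OC)c(C(=O)C=P(c3ccccc3)(c3ccccc3)c3ccccc3)c(OC(=O)c3ccc(OC)cc3)c2OC)cc1 | intermediate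
18 | 5,6,8-trimethoxy-2-(4-methoxyphenyl)-4-oxo-4H-chromen-7-yl 4-methoxybenzoate | COc1ccc(C(=O)Oc2c(OC)c(OC)c3c(=O)cc(-c4ccc(OC)cc4)oc3c2OC)cc1 | intermediate
19 | 7-hydroxy-5,6,8-trimethoxy-2-(4-methoxyphenyl)-4H-chromen-4-one (7-hydroxy-4',5,6,8-tetramethoxyflavone) | COc1ccc(-c2cc(=O)c3c(OC)c(OC)c(O)c(OC)c3o2)cc1 | target

**Step count**

Total: 8 steps. Longest linear sequence: 7 steps (steps 1–5, 7 and 8, from 1); step 6 is a one-step branch.

**Steps most likely to fail, with fallbacks**

Step 7. Acylation of the bulky silyl ylide at a carboxyl carbon flanked by two ortho substituents may be slower than its attack on an aryl ester carbonyl. On heating, the acyl ylide may also transfer the neighbouring aroyl group to carbon (collapse of the tetrahedral adduct with loss of phenoxide) instead of eliminating Ph3PO. The fallback replaces the olefination by enolate acyl transfer and cyclodehydration. It sets out from 5, which would be lithiated as in step 3 (via 6) and quenched with N-methoxy-N-methylacetamide to give 1-[2,3,5,6-tetramethoxy-4-(propan-2-yloxy)phenyl]ethanone F1. BCl3 in CH2Cl2 would then give 1-(2,4-dihydroxy-3,5,6-trimethoxyphenyl)ethanone F2, and acylation with 9 (pyridine, DMAP) would give 4-acetyl-2,5,6-trimethoxy-1,3-phenylene bis(4-methoxybenzoate) F3. A Baker–Venkataraman rearrangement with LiN(SiMe3)2 in THF would move the ortho aroyl group to carbon and give 3-hydroxy-2,5,6-trimethoxy-4-[3-(4-methoxyphenyl)-3-oxopropanoyl]phenyl 4-methoxybenzoate F4. Cyclodehydration with H2SO4 in AcOH would close ring C and come back to the route at 18.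

Step 4. The ether cleavage may run on (loss of the second ortho or of a flanked meta methyl group), and the electron-rich salicylic acid may lose CO2 by protodecarboxylation during the acidic work-up. The fallback carries the carbon at the aldehyde oxidation level, where chelation-controlled demethylation by BCl3 is best precedented and decarboxylation is impossible. It sets out from 5: lithiation as in step 3 and a DMF quench would give 2,3,5,6-tetramethoxy-4-(propan-2-yloxy)benzaldehyde F5. BCl3 in CH2Cl2 at −78 to 0 °C would give 2,4-dihydroxy-3,5,6-trimethoxybenzaldehyde F6, and acylation with 9 (pyridine, DMAP) would give 4-formyl-2,5,6-trimethoxy-1,3-phenylene bis(4-methoxybenzoate) F7. Pinnick oxidation (NaClO2, NaH2PO4, 2-methyl-2-butene, t-BuOH–H2O) would come back to the route at 10.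

Step 5. Acylation of the hydrogen-bonded, doubly flanked 2-hydroxyl may stay incomplete while the reagent is diverted into anhydride formation at the free carboxyl group, and the acid product may be hard to separate from 4-methoxybenzoic acid. The fallback masks the carboxyl group first. It sets out from 8: selective carboxylate alkylation (BnBr, KHCO3, DMF) would give benzyl 2,4-dihydroxy-3,5,6-trimethoxybenzoate F8. Acylation with 9 (pyridine, DMAP, CH2Cl2), which can then be forced and purified on silica, would give benzyl 2,4-bis[(4-methoxybenzoyl)oxy]-3,5,6-trimethoxybenzoate F9. Hydrogenolysis (H2, 10% Pd/C, EtOAc) would come back to the route at 10.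

**Further compounds**

F1 | step 7 | 1-[2,3,5,6-tetramethoxy-4-(propan-2-yloxy)phenyl]ethanone | COc1c(OC)c(C(C)=O)c(OC)c(OC)c1OC(C)C
F2 | step 7 | 1-(2,4-dihydroxy-3,5,6-trimethoxyphenyl)ethanone | COc1c(O)c(OC)c(O)c(C(C)=O)c1OC
F3 | step 7 | 4-acetyl-2,5,6-trimethoxy-1,3-phenylene bis(4-methoxybenzoate) | COc1ccc(C(=O)Oc2c(OC)c(OC)c(C(C)=O)c(OC(=O)c3ccc(OC)cc3)c2OC)cc1
F4 | step 7 | 3-hydroxy-2,5,6-trimethoxy-4-[3-(4-methoxyphenyl)-3-oxopropanoyl]phenyl 4-methoxybenzoate | COc1ccc(C(=O)Oc2c(OC)c(OC)c(C(=O)CC(=O)c3ccc(OC)cc3)c(O)c2OC)cc1
F5 | step 4 | 2,3,5,6-tetramethoxy-4-(propan-2-yloxy)benzaldehyde | COc1c(OC)c(C=O)c(OC)c(OC)c1OC(C)C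
F6 | step 4 | 2,4-dihydroxy-3,5,6-trimethoxybenzaldehyde | COc1c(O)c(OC)c(O)c(C=O)c1OC
F7 | step 4 | 4-formyl-2,5,6-trimethoxy-1,3-phenylene bis(4-methoxybenzoate) | COc1ccc(C(=O)Oc2c(OC)c(OC)c(C=O)c(OC(=O)c3ccc(OC)cc3)c2OC)cc1
F8 | step 5 | benzyl 2,4-dihydroxy-3,5,6-trimethoxybenzoate | COc1c(O)c(OC)c(O)c(C(=O)OCc2ccccc2)c1OC
F9 | step 5 | benzyl 2,4-bis[(4-methoxybenzoyl)oxy]-3,5,6-trimethoxybenzoate | COc1ccc(C(=O)Oc2c(OC)c(OC)c(C(=O)OCc3ccccc3)c(OC(=O)c3ccc(OC)cc3)c2OC)cc1
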